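**Retrosynthetic overview**

- The ynone C(=O)–C(sp) bond is cut last (acyl Sonogashira): side-chain acid chloride of the chromanedione plus O-silylated (S,Z)-tetradec-6-ene-1,3-diyn-5-ol, the latter from (Z)-dec-2-enal and trimethylsilylbutadiyne by asymmetric alkynylation.
- The chromane-2,4-dione is opened at the lactone O1–C2 bond to a β-keto imide. The freed phenol displaces the oxazolidinone, and this pyranone ring is the only ring closed in the route (the benzene ring is bought).
- The β-keto imide comes from an aldol adduct assembled in one flask from a farnesyl ynamide, [2-(1,3-dioxolan-2-yl)ethyl]copper, an oxenoid oxygen and 2-silyloxybenzaldehyde; bonds formed are C3–CH2 (side chain) and C3–C4.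
- The plan rests on C3 of the chromane-2,4-dione ring, the quaternary stereocentre between lactone carbonyl C2 and ketone C4. It carries two primary alkyl groups (farnesyl CH2 and side-chain CH2) that face-selective alkylation could hardly tell apart; as the β-carbon of an ynamide it receives them one at a time with fixed geometry.
- The ynamide comes from (2E,6E)-farnesyl bromide and ethynylmagnesium bromide, bromination of the alkyne and copper-catalysed N-alkynylation of (S)-4-benzyloxazolidin-2-one.

Key step: step 6

Assumption: the enolate of step 6 is taken to react with its metal also bound to the oxazolidinone carbonyl, as N-acyloxazolidinone enolates do in alkylations. On that model the (S)-4-benzyl auxiliary leaves open the face that gives (S)-C3, and the (3S) carbinol label of the aldol adduct follows from a chair transition state and is provisional.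

**Route**

Step 1
Reactants: 1 (2E,6E)-farnesyl bromide; 2 ethynylmagnesium bromide
Product: 3 (4E,8E)-5,9,13-trimethyltetradeca-4,8,12-trien-1-yne
Conditions: 2 (2.5 equiv), CuCl (10 mol%), THF, 0 to 50 °C
Reagents that add atoms: none
Why: Copper-catalysed SN2 coupling of an alkynyl Grignard reagent with a primary allylic bromide should give the skipped enyne, the excess acetylide suppressing double alkylation and the E-alkenes staying untouched.

Step 2
Reactants: 3 (4E,8E)-5,9,13-trimethyltetradeca-4,8,12-trien-1-yne
Product: 4 (4E,8E)-1-bromo-5,9,13-trimethyltetradeca-4,8,12-trien-1-yne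
Conditions: NBS, AgNO3 (10 mol%), acetone, rt, dark
Reagents that add atoms: N-bromosuccinimide, O=C1CCC(=O)N1Br
Why: Silver-catalysed electrophilic bromination of the terminal alkyne (via the silver acetylide) is fast enough in dry acetone to outrun attack of NBS on the trisubstituted alkenes.

Step 3
Reactants: 4 (4E,8E)-1-bromo-5,9,13-trimethyltetradeca-4,8,12-trien-1-yne; 5 (S)-4-benzyloxazolidin-2-one
Product: 6 (S)-4-benzyl-3-[(4E,8E)-5,9,13-trimethyltetradeca-4,8,12-trien-1-yn-1-yl]oxazolidin-2-one
Conditions: CuSO4·5H2O (10 mol%), 1,10-phenanthroline (20 mol%), K3PO4, toluene, 70 °C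
Reagents that add atoms: none
Why: Copper-catalysed amidative cross-coupling of a 1-bromoalkyne with an oxazolidinone is the standard entry to chiral ynamides, and the mild phosphate base should leave the doubly activated CH2 and the auxiliary stereocentre untouched.

Step 4
Reactants: 7 salicylaldehyde
Product: 8 2-(tert-butyldimethylsilyloxy)benzaldehyde
Conditions: TBSCl, imidazole, DMF, rt
Reagents that add atoms: tert-butyldimethylsilyl chloride, CC(C)(C)[Si](C)(C)Cl
Why: Imidazole-promoted O-silylation masks the phenol as a fluoride-labile ether that tolerates organocopper and peroxide anion.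

Step 5
Reactants: 9 2-(2-bromoethyl)-1,3-dioxolane
Product: 10 [2-(1,3-dioxolan-2-yl)ethyl]magnesium bromide
Conditions: Mg turnings, THF (small volume), 20–25 °C
Reagents that add atoms: magnesium, [Mg]
Why: Oxidative insertion of magnesium gives the acetal-bearing Grignard reagent, which is stable when kept below about 30 °C and is diluted with Et2O for the next step.

Step 6
Reactants: 10 [2-(1,3-dioxolan-2-yl)ethyl]magnesium bromide; 6 (S)-4-benzyl-3-[(4E,8E)-5,9,13-trimethyltetradeca-4,8,12-trien-1-yn-1-yl]oxazolidin-2-one; 8 2-(tert-butyldimethylsilyloxy)benzaldehyde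
Product: 14 (S)-4-benzyl-3-[(2S,3S)-3-[2-(tert-butyldimethylsilyloxy)phenyl]-2-[2-(1,3-dioxolan-2-yl)ethyl]-3-hydroxy-2-[(2E,6E)-3,7,11-trimethyldodeca-2,6,10-trien-1-yl]propanoyl]oxazolidin-2-one (aldol adduct; 3S provisional), via organocopper reagent 11 (not isolated), via vinylcopper 12 (not isolated), via copper enolate 13 (not isolated)
Conditions: 10 + CuBr·SMe2 (1:1), Et2O/THF, −40 °C; 6, −40 to −10 °C; t-BuOOLi (from t-BuOOH + n-BuLi), THF, −78 °C; 8, −78 °C; aq. NH4Cl
Reagents that add atoms: tert-butyl hydroperoxide (used as its lithium salt), CC(C)(C)OO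
Why: Transmetalation of 10 with CuBr·SMe2 gives the monovalent organocopper 11, which adds syn across the ynamide with the alkyl group going to the carbon remote from nitrogen because the oxazolidinone carbonyl chelates copper at the nitrogen-bearing carbon, so vinylcopper 12 holds the new C3–CH2 bond with the dioxolanylethyl arm cis to copper and the farnesyl CH2 cis to nitrogen. The oxenoid t-BuOOLi then inserts oxygen into the C–Cu bond with retention to give the single (E)-enolate 13, which adds to aldehyde 8 through a closed six-membered (Zimmerman–Traxler) transition state to form the C3–C4 bond; no ring is closed in this step. The sequence is the known carbocupration–oxidation–aldol reaction of chiral ynamides for acyclic all-carbon quaternary centres, applied here to a functionalised Grignard reagent and a farnesyl-bearing ynamide. The quaternary centre is controlled by the fixed enolate geometry (which substituent sits where) together with the 4-benzyl group of the auxiliary (which face reacts), and the carbinol centre by the chair arrangement with the aryl group equatorial, the latter being provisional and erased in step 7. The step needs regioselective carbometalation (secured by carbamate chelation), geometric integrity of 12 and 13 (secured by staying at or below −10 °C and oxidising at −78 °C) and reaction at the ynamide and aldehyde only, the isolated trisubstituted alkenes, the acetal and the aryl silyl ether being inert to organocopper and peroxide anion. A cold quench should limit retro-aldol cleavage and silyl transfer from the phenol oxygen to the new alkoxide.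

Step 7
Reactants: 14 aldol adduct
Product: 15 (S)-4-benzyl-3-[(2S)-3-[2-(tert-butyldimethylsilyloxy)phenyl]-2-[2-(1,3-dioxolan-2-yl)ethyl]-3-oxo-2-[(2E,6E)-3,7,11-trimethyldodeca-2,6,10-trien-1-yl]propanoyl]oxazolidin-2-one
Conditions: Dess–Martin periodinane, NaHCO3, CH2Cl2, rt
Reagents that add atoms: none
Why: Dess–Martin oxidation should convert the hindered benzylic carbinol into the aryl ketone without base (no retro-aldol), removing the provisional stereocentre while the quaternary centre, having no α-hydrogen, cannot epimerise.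

Step 8
Reactants: 15 β-keto imide
Product: 17 (3S)-3-[2-(1,3-dioxolan-2-yl)ethyl]-3-[(2E,6E)-3,7,11-trimethyldodeca-2,6,10-trien-1-yl]chromane-2,4-dione, via phenol 16 (not isolated)
Conditions: TBAF, AcOH (1:1), THF, 0 °C; then Et3N, DMAP (cat.), rt
Reagents that add atoms: none
Why: Buffered fluoride cleaves the aryl silyl ether and the freed phenol attacks the exocyclic imide carbonyl in a 6-exo-trig acyl substitution (intramolecular transesterification of an N-acyloxazolidinone), closing the lactone ring and releasing the recoverable auxiliary, while the acetate buffer avoids free alkoxide or hydroxide that could cleave the non-enolisable β-dicarbonyl by retro-Claisen attack.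

Step 9
Reactants: 17 chromanedione acetal
Product: 18 3-[(3S)-2,4-dioxo-3-[(2E,6E)-3,7,11-trimethyldodeca-2,6,10-trien-1-yl]chroman-3-yl]propanal
Conditions: 1 M aq. HCl, THF, rt
Reagents that add atoms: water, O
Why: Acid-catalysed acetal hydrolysis under dilute conditions should release the aldehyde, the aryl lactone and the trisubstituted alkenes tolerating brief exposure to dilute acid at room temperature.

Step 10
Reactants: 18 aldehyde
Product: 19 3-[(3S)-2,4-dioxo-3-[(2E,6E)-3,7,11-trimethyldodeca-2,6,10-trien-1-yl]chroman-3-yl]propanoic acid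
Conditions: NaClO2, NaH2PO4, 2-methylbut-2-ene (excess), t-BuOH/H2O, 0 °C to rt
Reagents that add atoms: sodium chlorite, [Na+].[O-]Cl=O
Why: Pinnick oxidation takes the aldehyde to the acid at about pH 4, the excess 2-methylbut-2-ene trapping hypochlorous acid before it reaches the farnesyl alkenes and the lactone staying closed.

Step 11
Reactants: 20 dec-2-yn-1-ol
Product: 21 (Z)-dec-2-en-1-ol
Conditions: H2 (1 atm), Pd/CaCO3 poisoned with Pb(OAc)2, quinoline, EtOAc, rt
Reagents that add atoms: none
Why: Lindlar semihydrogenation delivers both hydrogens to one face of the alkyne and so gives the Z-alkene.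

Step 12
Reactants: 21 (Z)-dec-2-en-1-ol
Product: 22 (Z)-dec-2-enal
Conditions: Dess–Martin periodinane, NaHCO3, CH2Cl2, 0 °C
Reagents that add atoms: none
Why: Buffered Dess–Martin oxidation of the allylic alcohol should give the Z-enal without acid- or base-induced isomerisation, and the aldehyde is used at once.

Step 13
Reactants: 23 1,4-bis(trimethylsilyl)buta-1,3-diyne
Product: 25 buta-1,3-diyn-1-yl(trimethyl)silane, via lithium acetylide 24 (not isolated)
Conditions: MeLi·LiBr (1.0 equiv), Et2O, rt; aq. NH4Cl, 0 °C; kept as Et2O solution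
Reagents that add atoms: none
Why: Nucleophilic desilylation by methyllithium stops after one silyl group because the resulting acetylide is deactivated towards a second attack, and protonation gives the terminal diyne.

Step 14
Reactants: 25 buta-1,3-diyn-1-yl(trimethyl)silane; 22 (Z)-dec-2-enal
Product: 27 (5S,6Z)-1-(trimethylsilyl)tetradec-6-ene-1,3-diyn-5-ol, via alkynylzinc 26 (not isolated)
Conditions: 25 (4 equiv), ZnEt2, Cy2NH (5 mol%), Et2O, rt; (R)-BINOL (40 mol%); Ti(OiPr)4; then 22, rt
Reagents that add atoms: none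
Why: BINOL–titanium-catalysed asymmetric addition of an alkynylzinc reagent to an aldehyde is known for terminal 1,3-diynes and enals, and by the established sense of this catalyst the (R)-ligand is expected to set the (S)-carbinol (to be confirmed by Mosher ester analysis), the Z-alkene being carried through from 22.

Step 15
Reactants: 27 (5S,6Z)-1-(trimethylsilyl)tetradec-6-ene-1,3-diyn-5-ol
Product: 28 tert-butyldimethyl{[(5S,6Z)-1-(trimethylsilyl)tetradec-6-ene-1,3-diyn-5-yl]oxy}silane
Conditions: TBSCl, imidazole, DMF, rt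
Reagents that add atoms: tert-butyldimethylsilyl chloride, CC(C)(C)[Si](C)(C)Cl
Why: O-silylation protects the carbinol against acylation in step 17 without touching the stereocentre.

Step 16
Reactants: 28 bis-silylated diynol
Product: 29 tert-butyldimethyl{[(5S,6Z)-tetradec-6-ene-1,3-diyn-5-yl]oxy}silane
Conditions: K2CO3 (cat.), MeOH, 0 °C to rt
Reagents that add atoms: none
Why: Base-catalysed methanolysis cleaves the C(sp)–Si bond selectively, the secondary O–TBS ether being stable to carbonate in methanol; the terminal diyne is used promptly.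

Step 17
Reactants: 19 acid; 29 terminal diyne
Product: 31 (3S)-3-[(8S,9Z)-8-(tert-butyldimethylsilyloxy)-3-oxoheptadec-9-ene-4,6-diyn-1-yl]-3-[(2E,6E)-3,7,11-trimethyldodeca-2,6,10-trien-1-yl]chromane-2,4-dione, via acid chloride 30 (not isolated)
Conditions: 1-chloro-N,N,2-trimethylprop-1-en-1-amine, CH2Cl2, 0 °C to rt; then 29, PdCl2(PPh3)2 (3 mol%), CuI (6 mol%), Et3N, THF (degassed), rt
Reagents that add atoms: none
Why: The α-chloroenamine forms the acid chloride under neutral conditions (no HCl to add to the farnesyl alkenes), and acyl Sonogashira coupling of the terminal diyne then makes the C(=O)–C(sp) bond with only a tertiary amine present, which the chromanedione tolerates.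

Step 18
Reactants: 31 silylated ynone
Product: 32 (3S)-3-[(8S,9Z)-8-hydroxy-3-oxoheptadec-9-ene-4,6-diyn-1-yl]-3-[(2E,6E)-3,7,11-trimethyldodeca-2,6,10-trien-1-yl]chromane-2,4-dione
Conditions: HF·pyridine, pyridine, THF, 0 °C to rt
Reagents that add atoms: none
Why: Mildly acidic fluoride desilylation frees the secondary alcohol while sparing the diynone and the chromane-2,4-dione, which basic fluoride would attack; no stereocentre is touched.

**Compound list**

1 | (2E,6E)-farnesyl bromide | BrC/C=C(\C)CC/C=C(\C)CCC=C(C)C | starting material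
2 | ethynylmagnesium bromide | Br[Mg]C#C | starting material
3 | (4E,8E)-5,9,13-trimethyltetradeca-4,8,12-trien-1-yne | C#CC/C=C(\C)CC/C=C(\C)CCC=C(C)C | intermediate
4 | (4E,8E)-1-bromo-5,9,13-trimethyltetradeca-4,8,12-trien-1-yne | BrC#CC/C=C(\C)CC/C=C(\C)CCC=C(C)C | intermediate
5 | (S)-4-benzyloxazolidin-2-one | O=C1N[C@@H](Cc2ccccc2)CO1 | starting material
6 | (S)-4-benzyl-3-[(4E,8E)-5,9,13-trimethyltetradeca-4,8,12-trien-1-yn-1-yl]oxazolidin-2-one | O=C1OC[C@H](Cc2ccccc2)N1C#CC/C=C(\C)CC/C=C(\C)CCC=C(C)C | intermediate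
7 | salicylaldehyde | O=Cc1ccccc1O | starting material
8 | 2-(tert-butyldimethylsilyloxy)benzaldehyde | O=Cc1ccccc1O[Si](C)(C)C(C)(C)C | intermediate
9 | 2-(2-bromoethyl)-1,3-dioxolane | BrCCC1OCCO1 | starting material
10 | [2-(1,3-dioxolan-2-yl)ethyl]magnesium bromide | Br[Mg]CCC1OCCO1 | intermediate
11 | [2-(1,3-dioxolan-2-yl)ethyl]copper (as its MgBr2 complex) | [Cu]CCC1OCCO1 | intermediate
12 | (S)-4-benzyl-3-[(1E,4E,8E)-1-cuprio-2-[2-(1,3-dioxolan-2-yl)ethyl]-5,9,13-trimethyltetradeca-1,4,8,12-tetraen-1-yl]oxazolidin-2-one (copper cis to the dioxolanylethyl arm) | O=C1OC[C@H](Cc2ccccc2)N1/C([Cu])=C(/CCC3OCCO3)C/C=C(\C)CC/C=C(\C)CCC=C(C)C | intermediate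
13 | monovalent copper (E)-enolate of the imide: O-metalated (1E,4E,8E)-1-[(S)-4-benzyl-2-oxooxazolidin-3-yl]-2-[2-(1,3-dioxolan-2-yl)ethyl]-5,9,13-trimethyltetradeca-1,4,8,12-tetraen-1-olate (oxygen cis to the dioxolanylethyl arm) | O=C1OC[C@H](Cc2ccccc2)N1/C(O[Cu])=C(/CCC3OCCO3)C/C=C(\C)CC/C=C(\C)CCC=C(C)C | intermediate
14 | (S)-4-benzyl-3-[(2S,3S)-3-[2-(tert-butyldimethylsilyloxy)phenyl]-2-[2-(1,3-dioxolan-2-yl)ethyl]-3-hydroxy-2-[(2E,6E)-3,7,11-trimethyldodeca-2,6,10-trien-1-yl]propanoyl]oxazolidin-2-one (3S provisional) | O1CCOC1CC[C@@]([C@@H](O)c2ccccc2O[Si](C)(C)C(C)(C)C)(C/C=C(\C)CC/C=C(\C)CCC=C(C)C)C(=O)N3[C@@H](Cc4ccccc4)COC3=O | intermediate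
15 | (S)-4-benzyl-3-[(2S)-3-[2-(tert-butyldimethylsilyloxy)phenyl]-2-[2-(1,3-dioxolan-2-yl)ethyl]-3-oxo-2-[(2E,6E)-3,7,11-trimethyldodeca-2,6,10-trien-1-yl]propanoyl]oxazolidin-2-one | O1CCOC1CC[C@@](C(=O)c2ccccc2O[Si](C)(C)C(C)(C)C)(C/C=C(\C)CC/C=C(\C)CCC=C(C)C)C(=O)N3[C@@H](Cc4ccccc4)COC3=O | intermediate
16 | (S)-4-benzyl-3-[(2S)-2-[2-(1,3-dioxolan-2-yl)ethyl]-3-(2-hydroxyphenyl)-3-oxo-2-[(2E,6E)-3,7,11-trimethyldodeca-2,6,10-trien-1-yl]propanoyl]oxazolidin-2-one | O1CCOC1CC[C@@](C(=O)c2ccccc2O)(C/C=C(\C)CC/C=C(\C)CCC=C(C)C)C(=O)N3[C@@H](Cc4ccccc4)COC3=O | intermediate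
17 | (3S)-3-[2-(1,3-dioxolan-2-yl)ethyl]-3-[(2E,6E)-3,7,11-trimethyldodeca-2,6,10-trien-1-yl]chromane-2,4-dione | O1CCOC1CC[C@@]2(C/C=C(\C)CC/C=C(\C)CCC=C(C)C)C(=O)Oc3ccccc3C2=O | intermediate
18 | 3-[(3S)-2,4-dioxo-3-[(2E,6E)-3,7,11-trimethyldodeca-2,6,10-trien-1-yl]chroman-3-yl]propanal | O=CCC[C@@]1(C/C=C(\C)CC/C=C(\C)CCC=C(C)C)C(=O)Oc2ccccc2C1=O | intermediate
19 | 3-[(3S)-2,4-dioxo-3-[(2E,6E)-3,7,11-trimethyldodeca-2,6,10-trien-1-yl]chroman-3-yl]propanoic acid | OC(=O)CC[C@@]1(C/C=C(\C)CC/C=C(\C)CCC=C(C)C)C(=O)Oc2ccccc2C1=O | intermediate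
20 | dec-2-yn-1-ol | CCCCCCCC#CCO | starting material
21 | (Z)-dec-2-en-1-ol | CCCCCCC/C=C\CO | intermediate
22 | (Z)-dec-2-enal | CCCCCCC/C=C\C=O | intermediate
23 | 1,4-bis(trimethylsilyl)buta-1,3-diyne | C[Si](C)(C)C#CC#C[Si](C)(C)C | starting material
24 | [4-(trimethylsilyl)buta-1,3-diyn-1-yl]lithium | [Li]C#CC#C[Si](C)(C)C | intermediate
25 | buta-1,3-diyn-1-yl(trimethyl)silane | C#CC#C[Si](C)(C)C | intermediate
26 | ethyl[4-(trimethylsilyl)buta-1,3-diyn-1-yl]zinc | CC[Zn]C#CC#C[Si](C)(C)C | intermediate
27 | (5S,6Z)-1-(trimethylsilyl)tetradec-6-ene-1,3-diyn-5-ol | CCCCCCC/C=C\[C@H](O)C#CC#C[Si](C)(C)C | intermediate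
28 | tert-butyldimethyl{[(5S,6Z)-1-(trimethylsilyl)tetradec-6-ene-1,3-diyn-5-yl]oxy}silane | CCCCCCC/C=C\[C@H](O[Si](C)(C)C(C)(C)C)C#CC#C[Si](C)(C)C | intermediate
29 | tert-butyldimethyl{[(5S,6Z)-tetradec-6-ene-1,3-diyn-5-yl]oxy}silane | CCCCCCC/C=C\[C@H](O[Si](C)(C)C(C)(C)C)C#CC#C | intermediate
30 | 3-[(3S)-2,4-dioxo-3-[(2E,6E)-3,7,11-trimethyldodeca-2,6,10-trien-1-yl]chroman-3-yl]propanoyl chloride | ClC(=O)CC[C@@]1(C/C=C(\C)CC/C=C(\C)CCC=C(C)C)C(=O)Oc2ccccc2C1=O | intermediate
31 | (3S)-3-[(8S,9Z)-8-(tert-butyldimethylsilyloxy)-3-oxoheptadec-9-ene-4,6-diyn-1-yl]-3-[(2E,6E)-3,7,11-trimethyldodeca-2,6,10-trien-1-yl]chromane-2,4-dione | CCCCCCC/C=C\[C@H](O[Si](C)(C)C(C)(C)C)C#CC#CC(=O)CC[C@@]1(C/C=C(\C)CC/C=C(\C)CCC=C(C)C)C(=O)Oc2ccccc2C1=O | intermediate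
32 | (3S)-3-[(8S,9Z)-8-hydroxy-3-oxoheptadec-9-ene-4,6-diyn-1-yl]-3-[(2E,6E)-3,7,11-trimethyldodeca-2,6,10-trien-1-yl]chromane-2,4-dione | CCCCCCC/C=C\[C@H](O)C#CC#CC(=O)CC[C@@]1(C/C=C(\C)CC/C=C(\C)CCC=C(C)C)C(=O)Oc2ccccc2C1=O | target

**Step count**

Total: 18 steps. Longest linear sequence: 10 steps (1, 2, 3, 6, 7, 8, 9, 10, 17, 18).

**Steps most likely to fail**

Step 6. The acetal-bearing organocopper may add slowly or incompletely in a medium that contains THF, the enolate may lose its geometry if the mixture warms, and the crowded aldolate may revert by retro-aldol cleavage or pass its silyl group from the phenol oxygen to the alkoxide. The face of attack may also be the reverse of that assumed, which the antipodal auxiliary alone would correct. The fallback abandons the ynamide and builds C3 by conjugate addition. It sets out from 1: 4-hydroxycoumarin F1 is C-alkylated at C3 with 1 (K2CO3, acetone, some O-alkylation accepted) to give ferulenol F2. Michael addition of F2 to acrolein F3 under a quinidine- or quinine-derived bifunctional base (organocatalytic addition of an α-substituted cyclic β-dicarbonyl compound to an enal) then gives aldehyde 18 directly. The pseudo-enantiomeric catalyst is chosen for (S)-C3 and a chiral-phase separation is added if enantiopurity is insufficient. The route is rejoined at 18.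

Step 14. The Z-enal may isomerise to the E-isomer under the Lewis-acidic titanium/zinc medium during the slow room-temperature addition, and enantiocontrol may be incomplete, which would carry through as an inseparable epimer of the target. The fallback sets out from 23 and 22: the lithium acetylide 24 is generated as in step 13 and added to 22 at −78 °C, where isomerisation is not expected, to give racemic (Z)-1-(trimethylsilyl)tetradec-6-ene-1,3-diyn-5-ol F4. Oxidation with MnO2 gives (Z)-1-(trimethylsilyl)tetradec-6-ene-1,3-diyn-5-one F5. CBS reduction with (S)-2-methyl-CBS-oxazaborolidine and catecholborane at −78 °C, the alkynyl group acting as the small substituent, should return 27; the oxazaborolidine antipode is taken if Mosher analysis shows the other sense. The route is rejoined at 27.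

Step 17. The terminal diyne may homocouple oxidatively under copper, the acid chloride may form a ketene with the amine, and the electron-poor diynone may suffer conjugate addition during the coupling. The fallback sets out from 18 and 29 and avoids both the acid chloride and palladium: Zn(OTf)2/Et3N-mediated addition of 29 to aldehyde 18 (toluene, rt) gives the propargylic alcohol (3S)-3-[(8S,9Z)-8-(tert-butyldimethylsilyloxy)-3-hydroxyheptadec-9-ene-4,6-diyn-1-yl]-3-[(2E,6E)-3,7,11-trimethyldodeca-2,6,10-trien-1-yl]chromane-2,4-dione F6 as a mixture of epimers at the new carbinol. Dess–Martin oxidation of F6 gives 31, where the route is rejoined.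

**Further compounds**

F1 | step 6 | 4-hydroxycoumarin | Oc1cc(=O)oc2ccccc12
F2 | step 6 | ferulenol, 4-hydroxy-3-[(2E,6E)-3,7,11-trimethyldodeca-2,6,10-trien-1-yl]-2H-chromen-2-one | Oc1c(C/C=C(\C)CC/C=C(\C)CCC=C(C)C)c(=O)oc2ccccc12
F3 | step 6 | acrolein | C=CC=O
F4 | step 14 | racemic (Z)-1-(trimethylsilyl)tetradec-6-ene-1,3-diyn-5-ol | CCCCCCC/C=C\C(O)C#CC#C[Si](C)(C)C
F5 | step 14 | (Z)-1-(trimethylsilyl)tetradec-6-ene-1,3-diyn-5-one | CCCCCCC/C=C\C(=O)C#CC#C[Si](C)(C)C
F6 | step 17 | (3S)-3-[(8S,9Z)-8-(tert-butyldimethylsilyloxy)-3-hydroxyheptadec-9-ene-4,6-diyn-1-yl]-3-[(2E,6E)-3,7,11-trimethyldodeca-2,6,10-trien-1-yl]chromane-2,4-dione | CCCCCCC/C=C\[C@H](O[Si](C)(C)C(C)(C)C)C#CC#CC(O)CC[C@@]1(C/C=C(\C)CC/C=C(\C)CCC=C(C)C)C(=O)Oc2ccccc2C1=O
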